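**Retrosynthetic overview**
1. Target ⇒ ring A last, by intramolecular Mannich reaction with CH2O (C3–C4); ring B before it, by NH3 aza-Michael addition and N-alkylation (N–C9a, N–C6) on the 16-membered carbocyclic bis-enone 15. C-9a, C-1 and C-3 are set by equilibration against the fixed C-9 centres.
2. 15 ⇒ key step: head-to-tail radical cyclodimerisation of the bromo Baylis–Hillman acetate 12 (two C26–C27 bonds, macrocycle formed first), then loss of AcOH.
3. 12 ⇒ Baylis–Hillman reaction of the α-branched aldehyde 8 with ethyl vinyl ketone 9.
4. 8 ⇒ ozonolysis of the alkene from a copper-catalysed asymmetric allylic alkylation of allylic bromide 3 with Grignard reagent 5 (sets C-9, the only centre that cannot equilibrate); 3 ⇒ cross-metathesis of 1 and 2.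
5. Ring order: 16-membered carbocycle → rings B → rings A.

Assumption: the SMILES is read as the C2-symmetric bis-quinolizidin-2-one with each half 1R,3R,9S,9aS (quinolizidine locants; C-23 to C-27 are the five methylenes from C-9 to C-1 of the other half).

**Step 1**
Reactants: 1 5-chloropent-1-ene; 2 (E)-1,4-dibromobut-2-ene
Product: 3 (E)-1-bromo-6-chlorohex-2-ene
Conditions: second-generation Grubbs catalyst (2 mol %), 2 (3 equiv), CH2Cl2, 40 °C
Reagents that add atoms: none
Why: Olefin cross-metathesis of a terminal alkene with an excess of the symmetrical allylic dibromide gives the cross product mainly as the E isomer (thermodynamic control), and the primary chloride is inert to the ruthenium carbene.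

**Step 2**
Reactants: 3 (E)-1-bromo-6-chlorohex-2-ene; 4 (4-bromobutoxy)(tert-butyl)dimethylsilane
Product: 6 (S)-tert-butyl{[5-(3-chloropropyl)hept-6-en-1-yl]oxy}dimethylsilane, via Grignard reagent 5 (not isolated)
Conditions: 4, Mg, Et2O, 35 °C; then 3, CuBr·SMe2 (3 mol %), (S,S)-Taniaphos (3.3 mol %), CH2Cl2, −78 °C
Reagents that add atoms: none
Why: Copper-catalysed asymmetric allylic alkylation (SN2′-selective Grignard substitution of an E-allylic bromide) gives the branched product and sets C-9 as (S) by face-selective alkyl delivery to the γ-carbon, the (S,S) ligand being chosen by analogy with the sense reported for E-allylic bromides and to be confirmed on the first run, while alkyl chloride and silyl ether do not react at −78 °C.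

**Step 3**
Reactants: 6 (S)-tert-butyl{[5-(3-chloropropyl)hept-6-en-1-yl]oxy}dimethylsilane
Product: 7 (S)-7-bromo-3-(3-chloropropyl)hept-1-ene
Conditions: Ph3PBr2, CH2Cl2, 0 °C to rt
Reagents that add atoms: triphenylphosphine dibromide, BrP(Br)(c1ccccc1)(c1ccccc1)c1ccccc1
Why: Ph3PBr2 turns a primary silyl ether directly into the bromide (bromide takes the silyl group, then SN2 displacement of the alkoxyphosphonium ion), which touches neither the alkene, the chloride nor the stereocentre.

**Step 4**
Reactants: 7 (S)-7-bromo-3-(3-chloropropyl)hept-1-ene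
Product: 8 (S)-6-bromo-2-(3-chloropropyl)hexanal
Conditions: O3, CH2Cl2, −78 °C; then Me2S, −78 °C to rt; used crude
Reagents that add atoms: ozone, [O-][O+]=O
Why: Ozonolysis with reductive work-up cleaves the monosubstituted alkene to the α-branched aldehyde under neutral, cold conditions that do not epimerise C-9 and leave alkyl bromide and chloride alone.

**Step 5**
Reactants: 8 (S)-6-bromo-2-(3-chloropropyl)hexanal; 9 pent-1-en-3-one
Product: 11 (6S)-10-bromo-6-(3-chloropropyl)-5-hydroxy-4-methylidenedecan-3-one (C-5 epimers), via chloromethyl aldol 10 (not isolated)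
Conditions: TiCl4 (1.2 equiv), Bu4NI (0.2 equiv), CH2Cl2, −78 to −30 °C; then Et3N, 0 °C
Reagents that add atoms: none
Why: TiCl4-mediated Morita–Baylis–Hillman reaction (chloride conjugate addition to the activated enone, titanium enolate aldol addition to 8, then E1cB loss of HCl with Et3N) runs cold and without a nucleophilic amine, so the α-stereocentre of 8 and both alkyl halides survive, and the new carbinol centre is destroyed later.

**Step 6**
Reactants: 11 (6S)-10-bromo-6-(3-chloropropyl)-5-hydroxy-4-methylidenedecan-3-one
Product: 12 (6S)-10-bromo-6-(3-chloropropyl)-4-methylidene-3-oxodecan-5-yl acetate (C-5 epimers)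
Conditions: Ac2O, pyridine, DMAP (cat.), CH2Cl2, 0 °C
Reagents that add atoms: acetic anhydride, CC(=O)OC(C)=O
Why: DMAP-catalysed O-acylation of the secondary allylic alcohol installs the leaving group for the later elimination, at 0 °C to avoid allylic transposition.

**Step 7**
Reactants: 12 (6S)-10-bromo-6-(3-chloropropyl)-4-methylidene-3-oxodecan-5-yl acetate (two molecules)
Product: 15 1,1'-[(3S,11S)-3,11-bis(3-chloropropyl)cyclohexadeca-1,9-diene-1,9-diyl]di(propan-1-one) (E/Z mixture), via linear dimer 13 (not isolated), via macrocyclic bis-acetate 14 (not isolated)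
Conditions: (TMS)3SiH (2.6 equiv, syringe pump, 12 h), Et3B (0.3 equiv)/air, PhH, 25 °C, 0.03 M in 12; then DBU (3 equiv), 0 °C, 1 h
Reagents that add atoms: none
Why: Proposed new method: the silyl radical abstracts bromine in preference to chlorine, the primary C-26 radical adds to the methylidene carbon (C-27) of a second molecule (Giese addition; closest precedents are tin- or silane-mediated endo radical macrocyclisations onto acrylates and enones, and radical additions to Baylis–Hillman acetates), the second C-26 radical closes the 16-membered ring head to tail because the only monomeric alternative is an eight-membered ring, and DBU-induced E1cB loss of acetic acid turns both β-acetoxy ketones into enones, erasing the C-1 and carbinol centres while C-9 is untouched.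

**Step 8**
Reactants: 15 1,1'-[(3S,11S)-3,11-bis(3-chloropropyl)cyclohexadeca-1,9-diene-1,9-diyl]di(propan-1-one)
Product: 17 target bis-quinolizidin-2-one macrocycle (1R,3R,9S,9aS in each half), via bis-piperidine diketone 16 (not isolated)
Conditions: NH3 (7 M in MeOH, large excess), NaI (0.2 equiv), 50 °C, sealed tube, 0.005 M; evaporate; then CH2O (37 % aq., 3 equiv), AcOH, MeOH, 45 °C
Reagents that add atoms: ammonia, N; formaldehyde, C=O
Why: Aza-Michael addition of NH3 and intramolecular N-alkylation by the chloropropyl arm close ring B with C-9a equilibrating (retro-Michael) trans to the fixed C-9 substituent, and the pelletierine-type intramolecular Mannich reaction of the secondary amine with formaldehyde at the ethyl ketone α-carbon then closes ring A, acid-catalysed enolisation being expected to leave the C-3 methyl equatorial and the C-1 chain axial (no 1,9-peri clash), which is the configuration of the target.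

**Compound list**
1 | 5-chloropent-1-ene | C=CCCCCl | starting material
2 | (E)-1,4-dibromobut-2-ene | BrC/C=C/CBr | starting material
3 | (E)-1-bromo-6-chlorohex-2-ene | BrC/C=C/CCCCl | intermediate
4 | (4-bromobutoxy)(tert-butyl)dimethylsilane (commercial silyl-protected 4-bromobutan-1-ol) | BrCCCCO[Si](C)(C)C(C)(C)C | starting material
5 | [4-(tert-butyldimethylsilyloxy)butyl]magnesium bromide | Br[Mg]CCCCO[Si](C)(C)C(C)(C)C | intermediate
6 | (S)-tert-butyl{[5-(3-chloropropyl)hept-6-en-1-yl]oxy}dimethylsilane | C=C[C@@H](CCCCO[Si](C)(C)C(C)(C)C)CCCCl | intermediate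
7 | (S)-7-bromo-3-(3-chloropropyl)hept-1-ene | C=C[C@@H](CCCCBr)CCCCl | intermediate
8 | (S)-6-bromo-2-(3-chloropropyl)hexanal | O=C[C@@H](CCCCBr)CCCCl | intermediate
9 | pent-1-en-3-one (ethyl vinyl ketone) | CCC(=O)C=C | starting material
10 | (6S)-10-bromo-4-(chloromethyl)-6-(3-chloropropyl)-5-hydroxydecan-3-one (titanium alkoxide in the flask; C-4/C-5 mixture) | CCC(=O)C(CCl)C(O)[C@@H](CCCCBr)CCCCl | intermediate
11 | (6S)-10-bromo-6-(3-chloropropyl)-5-hydroxy-4-methylidenedecan-3-one (C-5 epimers) | CCC(=O)C(=C)C(O)[C@@H](CCCCBr)CCCCl | intermediate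
12 | (6S)-10-bromo-6-(3-chloropropyl)-4-methylidene-3-oxodecan-5-yl acetate (C-5 epimers) | CCC(=O)C(=C)C(OC(C)=O)[C@@H](CCCCBr)CCCCl | intermediate
13 | linear head-to-tail dimer: C-26 of one unit bonded to C-27 of the other; one β-acetoxy ketone, one intact Baylis–Hillman acetate, one C–Br; both C-9 (S) | CCC(=O)C(=C)C(OC(C)=O)[C@H](CCCCl)CCCCCC(C(=O)CC)C(OC(C)=O)[C@@H](CCCCBr)CCCCl | intermediate
14 | (3S,11S)-3,11-bis(3-chloropropyl)-1,9-dipropanoylcyclohexadecane-2,10-diyl diacetate (mixture at C-1, C-2, C-9, C-10) | CCC(=O)C1CCCCC[C@@H](CCCCl)C(OC(C)=O)C(C(=O)CC)CCCCC[C@@H](CCCCl)C1OC(C)=O | intermediate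
15 | 1,1'-[(3S,11S)-3,11-bis(3-chloropropyl)cyclohexadeca-1,9-diene-1,9-diyl]di(propan-1-one) (E/Z mixture) | CCC(=O)C1=C[C@H](CCCCl)CCCCCC(C(=O)CC)=C[C@H](CCCCl)CCCCC1 | intermediate
16 | 16-membered carbocycle fused to two trans-2,3-disubstituted piperidines (9S,9aS in each half), propanoyl at C-1 and C-1' (C-1 epimers) | CCC(=O)C1CCCCC[C@H]2CCCN[C@@H]2C(C(=O)CC)CCCCC[C@H]2CCCN[C@H]12 | intermediate
17 | target: C2-symmetric bis(3-methylquinolizidin-2-one) macrocycle, 1R,3R,9S,9aS in each half | C[C@@H]1CN2CCC[C@@H]3CCCCC[C@H]4C(=O)[C@H](C)CN5CCC[C@H](CCCCC[C@@H](C1=O)[C@H]32)[C@@H]45 | target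

**Totals**
Total steps: 8. Longest linear sequence: 8 (1 → 3 → 6 → 7 → 8 → 11 → 12 → 15 → 17).
Joining two C-9 centres in step 7 puts most of the minor enantiomer of 12 into the separable (3R,11S) diastereomer, so 15 should have a higher ee than 6.

**Steps most likely to fail**

Step 7 (radical cyclodimerisation). The risks are the eight-membered monomer ring, linear oligomers, premature reduction of the C-26 radical, and 1,5-hydrogen transfer from C-9 (kept low by working at 25 °C). A realistic yield is 20–35 %. Fallback: make both additions intramolecular with a traceless tether. Set out from 11 and esterify two molecules with succinyl chloride (pyridine, DMAP, CH2Cl2) to give the succinate-tethered dimer F1. Under the same silane conditions at 2 mM, the first C-26 radical closes a 15-membered ring through the tether and the second closes the 16-membered carbocycle, giving the succinate-bridged bis-adduct F2. DBU then expels the tether as succinate in the two E1cB eliminations, and the route is rejoined at 15.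

Step 8 (double annulation and stereochemical outcome). The risks are intermolecular N-alkylation, a slow aza-Michael addition of NH3 to the hindered enone, and a diastereomer mixture if the C-1-axial/C-3-equatorial arrangement is not clearly favoured in the macrocycle. Retro-Mannich scrambling is also possible if the acid step is forced. Fallback: introduce nitrogen stoichiometrically and form N–C6 first. Set out from 15, displace both chlorides with NaN3 (DMF, 50 °C) to give the bis-azide F3, and reduce with PMe3 in THF/H2O. The primary amines then close ring B by intramolecular aza-Michael addition, rejoining the route at 16, which is treated with CH2O/AcOH as before.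

Step 5 (Baylis–Hillman reaction of an α-branched aldehyde). The risks are low conversion of the hindered aldehyde and oligomerisation of 9. Fallback: replace the conjugate addition–aldol sequence by a vinylchromium addition. Set out from 9; bromine in CH2Cl2 gives 1,2-dibromopentan-3-one F4, and Et3N eliminates HBr to give 2-bromopent-1-en-3-one F5. Nozaki–Hiyama–Kishi coupling of F5 with 8 (CrCl2, NiCl2 cat., DMF, rt) gives the allylic alcohol under neutral conditions, and the route is rejoined at 11.

**Further compounds**
F1 | step 7 | bis[(6S)-10-bromo-6-(3-chloropropyl)-4-methylidene-3-oxodecan-5-yl] butanedioate | CCC(=O)C(=C)C(OC(=O)CCC(=O)OC(C(=C)C(=O)CC)[C@@H](CCCCBr)CCCCl)[C@@H](CCCCBr)CCCCl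
F2 | step 7 | succinate-bridged 16-membered bis(β-acyloxy ketone), the diester analogue of 14 | CCC(=O)C1CCCCC[C@@H](CCCCl)C2OC(=O)CCC(=O)OC1[C@H](CCCCl)CCCCCC2C(=O)CC
F3 | step 8 | 1,1'-[(3S,11S)-3,11-bis(3-azidopropyl)cyclohexadeca-1,9-diene-1,9-diyl]di(propan-1-one) | CCC(=O)C1=C[C@H](CCCN=[N+]=[N-])CCCCCC(C(=O)CC)=C[C@H](CCCN=[N+]=[N-])CCCCC1
F4 | step 5 | 1,2-dibromopentan-3-one | CCC(=O)C(Br)CBr
F5 | step 5 | 2-bromopent-1-en-3-one | CCC(=O)C(Br)=C
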